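**Retrosynthetic overview**
1. 22 comes from 18 by functional-group work only: Δ1 hydrogenation, C8-OH → C8=O → C8=CH2, then desilylation.
2. Key step: 18 comes from the acyclic (2E,8Z)-undeca-2,8,10-trienoate 17 by one intramolecular Diels–Alder reaction (bonds C5–C10 and C3–C4). Rings A and B form at the same time, and C4, C5 and C10 are set from C9.
3. 17 comes from isopropenyl carbinol 14. The Z-diene is locked by a boron-tethered RCM and then made by Suzuki vinylation.
4. 14 comes from aldehyde 3 and E-allylboronate 12 by catalytic asymmetric anti-allylboration (C8–C9 bond, sets C9).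
5. 12 comes from 10 (SeO2, then borylation). 10 comes from Z-iodide 7 (from butynediol, fixes 13E) and homoprenyl Grignard. 3 comes from pent-4-enal and methyl methacrylate by cross-metathesis.

Assumption: the SMILES is read literally as (4S,5S,9S,10R,13E), so H-5, CH3-20, CO2Me-19 and the C9 side chain all lie on the β face (a cis-fused decalin, the 5-epimer of a normal labdan-19-oate).

Conventions: labdane numbering is used throughout. TBDPS = tert-butyldiphenylsilyl. SC = (3E)-5-(TBDPS-oxy)-3-[(TBDPS-oxy)methyl]pent-3-en-1-yl, that is –CH2CH2–C(CH2OTBDPS)=CH–CH2OTBDPS with the CH2CH2 chain cis to the CH2OTBDPS group on the =CH carbon.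

Step 1
Reactants: 1 pent-4-enal; 2 methyl methacrylate
Product: 3 methyl (2E)-2-methyl-6-oxohex-2-enoate
Conditions: Hoveyda–Grubbs II (2 mol %), 2 (5 equiv), CH2Cl2, 40 °C
Reagents that add atoms: none
Why: Olefin cross-metathesis of a terminal alkene with excess methacrylate is product-selective, tolerates the aldehyde, and gives the E-trisubstituted enoate (CO2Me trans to the chain), the geometry that later fixes C4 relative to C5.

Step 2
Reactants: 4 but-2-yne-1,4-diol
Product: 6 (2Z)-2-iodobut-2-ene-1,4-diol, via sodium cyclic alkenylalanate 5 (not isolated)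
Conditions: Red-Al (toluene soln), THF, 0 °C → rt; then I2, THF, −78 → 0 °C
Reagents that add atoms: iodine, II
Why: Alkoxide-directed trans-hydroalumination of a propargylic alcohol holds Al in a five-membered chelate cis to the distal CH2O group, and iodinolysis with retention gives only the Z-iodide (the two CH2OH groups trans).

Step 3
Reactants: 6 (2Z)-2-iodobut-2-ene-1,4-diol
Product: 7 (2Z)-1,4-bis(TBDPS-oxy)-2-iodobut-2-ene
Conditions: TBDPSCl (2.2 equiv), imidazole, DMF, rt
Reagents that add atoms: tert-butyl(chloro)diphenylsilane, CC(C)(C)[Si](Cl)(c1ccccc1)c1ccccc1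
Why: Standard imidazole-promoted silylation gives bulky, acid-stable ethers that survive all later steps and shield the side-chain olefin.

Step 4
Reactants: 7 (2Z)-1,4-bis(TBDPS-oxy)-2-iodobut-2-ene; 8 5-bromo-2-methylpent-2-ene
Product: 10 (2E)-1,4-bis(TBDPS-oxy)-2-(4-methylpent-3-enyl)but-2-ene, via 4-methylpent-3-enylmagnesium bromide 9 (not isolated)
Conditions: 8, Mg, THF, rt; then 7, PdCl2(dppf) (3 mol %), THF, 0 °C → rt
Reagents that add atoms: none
Why: In this Kumada–Corriu sp3–sp2 coupling the wide-bite-angle dppf ligand outruns β-hydride elimination, and retention at the alkenyl carbon places C12 cis to C15 (the 13E olefin of the target).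

Step 5
Reactants: 10 (2E)-1,4-bis(TBDPS-oxy)-2-(4-methylpent-3-enyl)but-2-ene
Product: 11 (2E,6E)-8-(TBDPS-oxy)-6-[(TBDPS-oxy)methyl]-2-methylocta-2,6-dien-1-ol
Conditions: SeO2 (0.2 equiv), t-BuOOH (2 equiv), salicylic acid (0.1 equiv), CH2Cl2, 0 °C → rt
Reagents that add atoms: selenium dioxide (catalytic O-transfer agent), O=[Se]=O; tert-butyl hydroperoxide (terminal O source), CC(C)(C)OO
Why: Sharpless–Umbreit allylic oxidation (ene reaction then [2,3]-shift) attacks the electron-rich terminal prenyl unit rather than the olefin deactivated by two allylic silyloxy groups, and it oxidises only the E-methyl group.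

Step 6
Reactants: 11 (2E,6E)-8-(TBDPS-oxy)-6-[(TBDPS-oxy)methyl]-2-methylocta-2,6-dien-1-ol
Product: 12 pinacol (2E,6E)-8-(TBDPS-oxy)-6-[(TBDPS-oxy)methyl]-2-methylocta-2,6-dien-1-ylboronate
Conditions: B2pin2 (1.2 equiv), [Pd(MeCN)4](BF4)2 (5 mol %), DMSO/MeOH/THF, 40 °C
Reagents that add atoms: bis(pinacolato)diboron, CC1(C)OB(OC1(C)C)B1OC(C)(C)C(C)(C)O1
Why: Pd-catalysed direct borylation of an allylic alcohol proceeds through the syn-η3-allyl complex with C–B bond formation at the unhindered CH2 terminus, so the linear E-allylboronate forms while silyl ethers do not ionise.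

Step 7
Reactants: 12 pinacol (2E,6E)-8-(TBDPS-oxy)-6-[(TBDPS-oxy)methyl]-2-methylocta-2,6-dien-1-ylboronate; 3 methyl (2E)-2-methyl-6-oxohex-2-enoate
Product: 14 methyl (2E,6S,7R)-6-hydroxy-2,8-dimethyl-7-SC-nona-2,8-dienoate, via pinacol borate ester 13 (not isolated)
Conditions: (R)-TRIP (5 mol %), 4 Å MS, toluene, −30 °C; aq. work-up
Reagents that add atoms: none
Why: In this chiral-phosphoric-acid-catalysed allylboration the closed chair transition state converts the E-boronate into the anti adduct and (R)-TRIP directs attack to the Re face of the aldehyde, which sets C9 with the target configuration and C8 as 8S (removed later).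

Step 8
Reactants: 14 methyl (2E,6S,7R)-6-hydroxy-2,8-dimethyl-7-SC-nona-2,8-dienoate
Product: 16 cyclic butyl alkenylboronate (six-membered ring O-B(OBu)-CH=C(CH3)-C9-C8; C8 chain trans to SC), via mixed butyl vinylboronate 15 (not isolated)
Conditions: CH2=CHB(OBu)2 (1.5 equiv), CH2Cl2, rt, evaporate BuOH; Grubbs II (10 mol %), toluene, 80 °C, Ar sparge; used crude
Reagents that add atoms: vinylboronic acid dibutyl ester, C=CB(OCCCC)OCCCC
Why: Boron-tethered ring-closing metathesis engages only the vinylboronate and the 1,1-disubstituted isopropenyl group (both trisubstituted olefins are inert), and the six-membered ring forces boron, the future vinyl position, to be cis to C9.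

Step 9
Reactants: 16 cyclic butyl alkenylboronate
Product: 17 methyl (2E,6S,7R,8Z)-6-hydroxy-2,8-dimethyl-7-SC-undeca-2,8,10-trienoate
Conditions: CH2=CHBr (THF soln, 5 equiv), Pd(PPh3)4 (5 mol %), aq. K3PO4, THF, 45 °C
Reagents that add atoms: vinyl bromide, C=CBr
Why: Suzuki–Miyaura coupling proceeds with retention at the alkenylboron carbon, so the vinyl group ends cis to C9 (Z-diene), the C8 hydroxyl is released, and the enoate is untouched by the mild base.

Step 10
Reactants: 17 methyl (2E,6S,7R,8Z)-6-hydroxy-2,8-dimethyl-7-SC-undeca-2,8,10-trienoate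
Product: 18 methyl 8β-hydroxy-15,16-bis(TBDPS-oxy)-5β(H)-labda-1,13E-dien-19-oate (cis-decalin)
Conditions: toluene (0.01 M), BHT (10 mol %), sealed tube, 180 °C, 48 h
Reagents that add atoms: none
Why: In this type-1 intramolecular Diels–Alder reaction the tether sits on the inside (Z) position of the diene, so only the tether-exo/ester-endo transition state is reachable and the ring fusion must be cis (H5 syn to CH3-20), while suprafacial addition to the E-enoate puts CO2Me syn to H5, and A(1,3) strain at C9 (H9 in the diene plane, C8 toward the dienophile, SC away) selects the diene face, so C4, C5 and C10 are all set from C9 with SC cis to CH3-20.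

Step 11
Reactants: 18 methyl 8β-hydroxy-15,16-bis(TBDPS-oxy)-5β(H)-labda-1,13E-dien-19-oate
Product: 19 methyl 8β-hydroxy-15,16-bis(TBDPS-oxy)-5β(H)-labd-13E-en-19-oate
Conditions: H2 (4 atm), RhCl(PPh3)3 (10 mol %), benzene/EtOH, rt
Reagents that add atoms: none
Why: Wilkinson homogeneous hydrogenation reduces the cis-disubstituted Δ1 olefin (as it does the Δ1 bond next to C10 in steroid 1,4-dienones) but not the trisubstituted Δ13 olefin flanked by two TBDPSOCH2 groups, and no stereocentre changes.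

Step 12
Reactants: 19 methyl 8β-hydroxy-15,16-bis(TBDPS-oxy)-5β(H)-labd-13E-en-19-oate
Product: 20 methyl 8-oxo-15,16-bis(TBDPS-oxy)-17-nor-5β(H)-labd-13E-en-19-oate
Conditions: Dess–Martin periodinane, NaHCO3, CH2Cl2, 0 °C → rt
Reagents that add atoms: none
Why: Buffered Dess–Martin oxidation is near-neutral, so the hindered C9–H next to quaternary C10 is not enolised and C9 keeps its configuration.

Step 13
Reactants: 20 methyl 8-oxo-15,16-bis(TBDPS-oxy)-17-nor-5β(H)-labd-13E-en-19-oate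
Product: 21 methyl 15,16-bis(TBDPS-oxy)-5β(H)-labda-8(17),13E-dien-19-oate
Conditions: Cp2TiMe2 (3 equiv), toluene, 75 °C, dark
Reagents that add atoms: dimethyltitanocene (Petasis reagent), C[Ti+2]C.c1cc[cH-]c1.c1cc[cH-]c1
Why: Petasis methylenation through Cp2Ti=CH2 ([2+2] then retro-[2+2]) is non-basic, so C9 cannot epimerise, and the ketone reacts far faster than the quaternary, hindered C19 methyl ester.

Step 14
Reactants: 21 methyl 15,16-bis(TBDPS-oxy)-5β(H)-labda-8(17),13E-dien-19-oate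
Product: 22 methyl (4S,5S,9S,10R,13E)-15,16-dihydroxylabda-8(17),13-dien-19-oate (target CNP0282002.1)
Conditions: TBAF, AcOH (1:1, 3 equiv each), THF, rt
Reagents that add atoms: none
Why: Buffered fluoride desilylation cleaves both Si–O bonds without touching the hindered methyl ester, either olefin or any stereocentre.

**Compound list**
1 | pent-4-enal | C=CCCC=O | starting material
2 | methyl methacrylate | C=C(C)C(=O)OC | starting material
3 | methyl (2E)-2-methyl-6-oxohex-2-enoate | COC(=O)/C(C)=C/CCC=O | intermediate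
4 | but-2-yne-1,4-diol | OCC#CCO | starting material
5 | sodium cyclic alkenylalanate (five-membered ring O–Al–C13=C14–C15; Al carries two 2-methoxyethoxy groups; CH2OH on C13) | [Na+].COCCO[Al-]1(OCCOC)OCC=C1CO | intermediate (not isolated)
6 | (2Z)-2-iodobut-2-ene-1,4-diol | I/C(=C\CO)CO | intermediate
7 | (2Z)-1,4-bis(TBDPS-oxy)-2-iodobut-2-ene | I/C(=C\CO[Si](c1ccccc1)(c1ccccc1)C(C)(C)C)CO[Si](c1ccccc1)(c1ccccc1)C(C)(C)C | intermediate
8 | 5-bromo-2-methylpent-2-ene | CC(C)=CCCBr | starting material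
9 | 4-methylpent-3-enylmagnesium bromide | CC(C)=CCC[Mg]Br | intermediate (not isolated)
10 | (2E)-1,4-bis(TBDPS-oxy)-2-(4-methylpent-3-enyl)but-2-ene | CC(C)=CCC/C(=C\CO[Si](c1ccccc1)(c1ccccc1)C(C)(C)C)CO[Si](c1ccccc1)(c1ccccc1)C(C)(C)C | intermediate
11 | (2E,6E)-8-(TBDPS-oxy)-6-[(TBDPS-oxy)methyl]-2-methylocta-2,6-dien-1-ol | OC/C(C)=C/CC/C(=C\CO[Si](c1ccccc1)(c1ccccc1)C(C)(C)C)CO[Si](c1ccccc1)(c1ccccc1)C(C)(C)C | intermediate
12 | pinacol (2E,6E)-8-(TBDPS-oxy)-6-[(TBDPS-oxy)methyl]-2-methylocta-2,6-dien-1-ylboronate | CC1(C)OB(OC1(C)C)C/C(C)=C/CC/C(=C\CO[Si](c1ccccc1)(c1ccccc1)C(C)(C)C)CO[Si](c1ccccc1)(c1ccccc1)C(C)(C)C | intermediate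
13 | pinacol borate ester (O-Bpin derivative) of 14 | COC(=O)/C(C)=C/CC[C@H](OB1OC(C)(C)C(C)(C)O1)[C@H](CC/C(=C\CO[Si](c1ccccc1)(c1ccccc1)C(C)(C)C)CO[Si](c1ccccc1)(c1ccccc1)C(C)(C)C)C(C)=C | intermediate (not isolated)
14 | methyl (2E,6S,7R)-6-hydroxy-2,8-dimethyl-7-SC-nona-2,8-dienoate (anti; C8 = 6S, C9 = 7R) | COC(=O)/C(C)=C/CC[C@H](O)[C@H](CC/C(=C\CO[Si](c1ccccc1)(c1ccccc1)C(C)(C)C)CO[Si](c1ccccc1)(c1ccccc1)C(C)(C)C)C(C)=C | intermediate
15 | mixed butyl vinylboronate of 14 (C8–O–B(OBu)–CH=CH2) | COC(=O)/C(C)=C/CC[C@H](OB(C=C)OCCCC)[C@H](CC/C(=C\CO[Si](c1ccccc1)(c1ccccc1)C(C)(C)C)CO[Si](c1ccccc1)(c1ccccc1)C(C)(C)C)C(C)=C | intermediate (not isolated)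
16 | cyclic butyl alkenylboronate (ring O–B(OBu)–CH=C(CH3)–C9–C8; C8 chain and SC trans) | COC(=O)/C(C)=C/CC[C@@H]1OB(OCCCC)C=C(C)[C@H]1CC/C(=C\CO[Si](c1ccccc1)(c1ccccc1)C(C)(C)C)CO[Si](c1ccccc1)(c1ccccc1)C(C)(C)C | intermediate
17 | methyl (2E,6S,7R,8Z)-6-hydroxy-2,8-dimethyl-7-SC-undeca-2,8,10-trienoate | COC(=O)/C(C)=C/CC[C@H](O)[C@H](CC/C(=C\CO[Si](c1ccccc1)(c1ccccc1)C(C)(C)C)CO[Si](c1ccccc1)(c1ccccc1)C(C)(C)C)/C(C)=C\C=C | intermediate
18 | methyl 8β-hydroxy-15,16-bis(TBDPS-oxy)-5β(H)-labda-1,13E-dien-19-oate (H5, CH3-20, CO2Me, SC and OH all β) | O[C@H]1CC[C@H]2[C@](C)(C=CC[C@]2(C)C(=O)OC)[C@H]1CC/C(=C\CO[Si](c1ccccc1)(c1ccccc1)C(C)(C)C)CO[Si](c1ccccc1)(c1ccccc1)C(C)(C)C | intermediate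
19 | methyl 8β-hydroxy-15,16-bis(TBDPS-oxy)-5β(H)-labd-13E-en-19-oate | O[C@H]1CC[C@H]2[C@](C)(CCC[C@]2(C)C(=O)OC)[C@H]1CC/C(=C\CO[Si](c1ccccc1)(c1ccccc1)C(C)(C)C)CO[Si](c1ccccc1)(c1ccccc1)C(C)(C)C | intermediate
20 | methyl 8-oxo-15,16-bis(TBDPS-oxy)-17-nor-5β(H)-labd-13E-en-19-oate | O=C1CC[C@H]2[C@](C)(CCC[C@]2(C)C(=O)OC)[C@H]1CC/C(=C\CO[Si](c1ccccc1)(c1ccccc1)C(C)(C)C)CO[Si](c1ccccc1)(c1ccccc1)C(C)(C)C | intermediate
21 | methyl 15,16-bis(TBDPS-oxy)-5β(H)-labda-8(17),13E-dien-19-oate | C=C1CC[C@H]2[C@](C)(CCC[C@]2(C)C(=O)OC)[C@H]1CC/C(=C\CO[Si](c1ccccc1)(c1ccccc1)C(C)(C)C)CO[Si](c1ccccc1)(c1ccccc1)C(C)(C)C | intermediate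
22 | methyl (4S,5S,9S,10R,13E)-15,16-dihydroxylabda-8(17),13-dien-19-oate | C=C1CC[C@H]2[C@](C)(CCC[C@]2(C)C(=O)OC)[C@H]1CC/C(=C\CO)CO | target

**Totals**
- Total step count: 14.
- Longest linear sequence: 13 steps (steps 2–14, from but-2-yne-1,4-diol).

**Three steps most likely to fail**

Step 10 (the cycloaddition) is the largest risk. A trisubstituted dienophile and a Z-trisubstituted diene must form two quaternary carbons, and a 1,5-hydrogen shift of the Z-diene competes at 180 °C. The fallback sets out from 17 and comes back at 18. It raises dienophile reactivity instead of temperature. DIBAL-H reduces the ester of 17 to the allylic diol F1. MnO2 then oxidises only the primary allylic alcohol, giving the (E)-2-methyl enal F2. This cyclises through the same Z-diene-enforced transition state with Me2AlCl (2.2 equiv, the first equivalent capping the C8 alkoxide) at −40 to 0 °C, or thermally near 110 °C, to the bicyclic aldehyde F3. Pinnick oxidation gives the carboxylic acid F4, and TMSCHN2 esterification returns to 18.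

Step 8 is the second risk, because the metathesis must close onto a hindered 1,1-disubstituted olefin through a labile boronate. The fallback sets out from 14 and comes back at 17, bypassing 16. It replaces the boron tether and Suzuki coupling with a silicon tether and Hiyama–Denmark coupling. Chlorodimethylvinylsilane and imidazole give the dimethyl(vinyl)silyl ether F5. Schrock's molybdenum alkylidene, which closes trisubstituted vinylsilanes, gives the cyclic alkenylsiloxane F6. Fluoride-free KOSiMe3 activation with Pd(dba)2 and vinyl bromide transfers the alkenyl group with retention, and aqueous work-up frees the C8 hydroxyl to give 17.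

Step 13 is the third risk, because the ketone is hindered and its C9 epimer is probably the more stable one. The fallback sets out from 20 and comes back at 21. It uses two-stage Peterson olefination in place of a titanium carbene. The weakly basic reagent TMSCH2Li/CeCl3 adds at −78 °C to give the β-hydroxysilane F7 (either C8 epimer serves). The carbonyl is then gone, so C9 is no longer enolisable. KH in THF at 0 °C triggers syn-elimination to 21.

**Further compounds**
F1 | step 10 | (2E,6S,7R,8Z)-2,8-dimethyl-7-SC-undeca-2,8,10-triene-1,6-diol | OC/C(C)=C/CC[C@H](O)[C@H](CC/C(=C\CO[Si](c1ccccc1)(c1ccccc1)C(C)(C)C)CO[Si](c1ccccc1)(c1ccccc1)C(C)(C)C)/C(C)=C\C=C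
F2 | step 10 | (2E,6S,7R,8Z)-6-hydroxy-2,8-dimethyl-7-SC-undeca-2,8,10-trienal | O=C/C(C)=C/CC[C@H](O)[C@H](CC/C(=C\CO[Si](c1ccccc1)(c1ccccc1)C(C)(C)C)CO[Si](c1ccccc1)(c1ccccc1)C(C)(C)C)/C(C)=C\C=C
F3 | step 10 | 8β-hydroxy-15,16-bis(TBDPS-oxy)-5β(H)-labda-1,13E-dien-19-al | O[C@H]1CC[C@H]2[C@](C)(C=CC[C@]2(C)C=O)[C@H]1CC/C(=C\CO[Si](c1ccccc1)(c1ccccc1)C(C)(C)C)CO[Si](c1ccccc1)(c1ccccc1)C(C)(C)C
F4 | step 10 | 8β-hydroxy-15,16-bis(TBDPS-oxy)-5β(H)-labda-1,13E-dien-19-oic acid | O[C@H]1CC[C@H]2[C@](C)(C=CC[C@]2(C)C(=O)O)[C@H]1CC/C(=C\CO[Si](c1ccccc1)(c1ccccc1)C(C)(C)C)CO[Si](c1ccccc1)(c1ccccc1)C(C)(C)C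
F5 | step 8 | dimethyl(vinyl)silyl ether of 14 | COC(=O)/C(C)=C/CC[C@H](O[Si](C)(C)C=C)[C@H](CC/C(=C\CO[Si](c1ccccc1)(c1ccccc1)C(C)(C)C)CO[Si](c1ccccc1)(c1ccccc1)C(C)(C)C)C(C)=C
F6 | step 8 | cyclic alkenylsiloxane (ring O–SiMe2–CH=C(CH3)–C9–C8) | COC(=O)/C(C)=C/CC[C@@H]1O[Si](C)(C)C=C(C)[C@H]1CC/C(=C\CO[Si](c1ccccc1)(c1ccccc1)C(C)(C)C)CO[Si](c1ccccc1)(c1ccccc1)C(C)(C)C
F7 | step 13 | methyl 8-hydroxy-17-(trimethylsilyl)-15,16-bis(TBDPS-oxy)-5β(H)-labd-13E-en-19-oate (C8 epimers) | C[Si](C)(C)CC1(O)CC[C@H]2[C@](C)(CCC[C@]2(C)C(=O)OC)[C@H]1CC/C(=C\CO[Si](c1ccccc1)(c1ccccc1)C(C)(C)C)CO[Si](c1ccccc1)(c1ccccc1)C(C)(C)C
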